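**Assumption:** In the key Rh step the quaternary cyclopropane carbon is assumed to react with retention, so the (R)-configured cyclopropane is required. The tartramide-dioxaborolane enantiomer is chosen to deliver it.

## Retrosynthetic overview
1. Target ← late, OH-directed epoxidation of the C6=C7 alkene of a diol, then selective esterification of the C9-OH with a protected 4-hydroxybenzoate.
2. The C1 tertiary carbinol comes from isopropyl addition to a C1 ketone. The C9-OH/C10-H pair comes from a Δ9,10 enone by Weitz–Scheffer epoxidation and SmI2 opening.
3. Key step: a Rh(I)-catalysed intramolecular [5+2] cycloaddition of a vinylcyclopropane–alkyne closes the 7-ring and the 5-ring in one operation. The quaternary cyclopropane carbon becomes C4, so its chirality is transferred.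
4. The vinylcyclopropane comes from citral: MeMgBr addition, Charette enantioselective cyclopropanation, ozonolysis, ethynylation and Wittig methylenation.

## Route

**Step 1**
Reactants: 1 citral (geranial)
Product: 2 (E)-4,8-dimethylnona-3,7-dien-2-ol (racemic carbinol)
Conditions: MeMgBr, Et2O, −78 → 0 °C
Reagents that add atoms: methylmagnesium bromide, C[Mg]Br
Why: 1,2-addition of a Grignard reagent to the conjugated aldehyde gives the allylic alcohol needed as a directing group, and the carbinol stereocentre is destroyed later.

**Step 2**
Reactants: 2
Product: 3 cyclopropylcarbinol, with the (R)-quaternary cyclopropane carbon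
Conditions: Et2Zn, CH2I2, tartramide-derived chiral dioxaborolane, CH2Cl2, −10 °C → rt
Reagents that add atoms: diiodomethane, ICI (CH2 source)
Why: Charette enantioselective Simmons–Smith cyclopropanation is directed by the allylic OH, so it selects the proximal trisubstituted alkene over the tail alkene and sets the quaternary carbon (reagent-controlled). The (E)-alkene puts the 1-hydroxyethyl group trans to the chain.

**Step 3**
Reactants: 3
Product: 4 cyclopropyl methyl ketone
Conditions: Dess–Martin periodinane, NaHCO3, CH2Cl2, rt
Reagents that add atoms: none
Why: Oxidation destroys the unwanted carbinol stereocentre and leaves the tail alkene untouched.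

**Step 4**
Reactants: 4
Product: 5 keto-aldehyde (the tail alkene is cleaved to CHO)
Conditions: O3, CH2Cl2/MeOH, −78 °C; then Me2S
Reagents that add atoms: ozone, [O-][O+]=O
Why: The tail alkene is the only alkene present, so ozonolysis is chemoselective. The cyclopropane and the ketone survive.

**Step 5**
Reactants: 5
Product: 6 propargylic alcohol (epimeric at C1)
Conditions: HC≡CMgBr (1.1 equiv), THF, −78 → 0 °C
Reagents that add atoms: ethynylmagnesium bromide, C#C[Mg]Br
Why: The aldehyde is far more electrophilic than the hindered cyclopropyl methyl ketone. Both C1 epimers converge at step 8.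

**Step 6**
Reactants: 6
Product: 7 vinylcyclopropane–alkyne (isopropenyl-cyclopropane with a propargylic alcohol tether)
Conditions: Ph3P=CH2 (from Ph3PCH3Br and KOtBu, 3 equiv), THF, 0 °C → rt
Reagents that add atoms: methylenetriphenylphosphorane, C=P(c1ccccc1)(c1ccccc1)c1ccccc1
Why: Wittig methylenation of the ketone gives the isopropenyl group, which later becomes C7(Me)=C8. The free OH only consumes one extra equivalent of ylide.

**Step 7 (key step)**
Reactants: 7
Product: 8 hydroazulene dienol (5-7 bicycle; C1 epimeric alcohol)
Conditions: [Rh(CO)2Cl]2 (5 mol %), toluene, 90 °C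
Reagents that add atoms: none
Why: Proposed new method: the closest known reaction is the Wender Rh-catalysed intramolecular [5+2] of vinylcyclopropanes with alkynes, extended here to a fully substituted cyclopropane carbon, an α-methylvinyl group and a free propargylic OH. Rh inserts into the proximal cyclopropane C–C bond with retention at the quaternary carbon, the terminal alkyne inserts into the Rh–C(quaternary) bond, and reductive elimination closes the ring. This forms C4–C10 and C8–C9 together, giving the 7-ring (C6=C7 and C9=C10 alkenes) and the 5-ring in one operation, with the angular methyl stereocentre transferred from the cyclopropane.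

**Step 8**
Reactants: 8
Product: 9 dienone (C1 ketone conjugated to C9=C10)
Conditions: Dess–Martin periodinane, NaHCO3, CH2Cl2, rt
Reagents that add atoms: none
Why: Oxidation of the allylic alcohol converts the C1 epimers to one compound.

**Step 9**
Reactants: 9
Product: 10 α,β-epoxy ketone (C9–C10 epoxide)
Conditions: 30% aq. H2O2, 2 M NaOH, MeOH/THF, 0 °C
Reagents that add atoms: hydrogen peroxide, OO
Why: Weitz–Scheffer nucleophilic epoxidation is selective for the enone alkene and leaves the electron-rich C6=C7 alkene alone. Hydroperoxide attacks C9 from the face anti to the angular methyl, so the epoxide oxygen lies on that face.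

**Step 10**
Reactants: 10
Product: 11 β-hydroxy ketone (C9-OH, C10-H, trans-fused)
Conditions: SmI2 (2.5 equiv), THF/MeOH, −78 °C
Reagents that add atoms: none
Why: SmI2 cleaves the α-C–O bond of α,β-epoxy ketones and keeps the O on C9. The samarium enolate is protonated at C10 from the convex face anti to the methyl, giving the trans ring fusion.

**Step 11**
Reactants: 11
Product: 12 diol (C1 tertiary carbinol, C9 secondary alcohol)
Conditions: iPrMgCl·LiCl, anhydrous CeCl3, THF, −78 → 0 °C
Reagents that add atoms: isopropylmagnesium chloride, CC(C)[Mg]Cl
Why: The organocerium reagent adds to the C1 ketone with little enolisation or reduction. It adds anti to the angular methyl, which places the OH cis to the methyl and the isopropyl on the opposite face; this is 1,3-type steric control.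

**Step 12**
Reactants: 12
Product: 13 epoxy diol (C6,C7-epoxide)
Conditions: mCPBA, NaHCO3, CH2Cl2, 0 °C
Reagents that add atoms: mCPBA, OOC(=O)c1cccc(Cl)c1
Why: Henbest-type hydroxyl-directed epoxidation delivers oxygen syn to the homoallylic C9-OH. This is also the face anti to the angular methyl, and a cis-epoxide cannot be opened intramolecularly by the C9 oxygen.

**Step 13**
Reactants: 13; 14 4-acetoxybenzoyl chloride
Product: 15 C9 4-acetoxybenzoate
Conditions: Et3N, DMAP, CH2Cl2, 0 °C → rt
Reagents that add atoms: 4-acetoxybenzoyl chloride, CC(=O)Oc1ccc(cc1)C(Cl)=O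
Why: Acylation is selective for the secondary C9-OH over the hindered tertiary C1-OH, and the epoxide survives the mild base.

**Step 14**
Reactants: 15
Product: 16 target
Conditions: N2H4·AcOH, DMF, rt
Reagents that add atoms: none
Why: Hydrazine acetate cleaves the labile phenolic acetate selectively and leaves the hindered secondary benzoate, the epoxide and the tertiary alcohol intact.

## Compound list
1 | citral (geranial) | CC(C)=CCC/C(C)=C/C=O | starting material
2 | (E)-4,8-dimethylnona-3,7-dien-2-ol | CC(O)/C=C(\C)CCC=C(C)C | intermediate
3 | 1-[(R)-2-methyl-2-(4-methylpent-3-enyl)cyclopropyl]ethanol, hydroxyethyl trans to the chain, carbinol epimeric | CC(O)[C@@H]1C[C@@]1(C)CCC=C(C)C | intermediate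
4 | corresponding cyclopropyl methyl ketone | CC(=O)[C@@H]1C[C@@]1(C)CCC=C(C)C | intermediate
5 | 3-(2-acetyl-1-methylcyclopropyl)propanal | CC(=O)[C@@H]1C[C@@]1(C)CCC=O | intermediate
6 | acetyl-cyclopropane propargylic alcohol, epimeric at C1 | CC(=O)[C@@H]1C[C@@]1(C)CCC(O)C#C | intermediate
7 | isopropenyl-cyclopropane alkynol (vinylcyclopropane–yne) | C=C(C)[C@@H]1C[C@@]1(C)CCC(O)C#C | intermediate
8 | hydroazulene dienol, angular-Me stereocentre set, C1 epimeric | OC1CC[C@]2(C)CC=C(C)CC=C12 | intermediate
9 | hydroazulene dienone (C1=O, Δ9,10, Δ6,7) | O=C1CC[C@]2(C)CC=C(C)CC=C12 | intermediate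
10 | 9,10-epoxy ketone (epoxide anti to Me) | O=C1CC[C@]2(C)CC=C(C)C[C@@H]3O[C@@]321 | intermediate
11 | β-hydroxy ketone (trans-fused, 9-OH) | O=C1CC[C@]2(C)CC=C(C)C[C@H](O)[C@H]21 | intermediate
12 | diol, 1-isopropyl-1,9-dihydroxy, Δ6,7 | CC(C)[C@]1(O)CC[C@]2(C)CC=C(C)C[C@H](O)[C@H]21 | intermediate
13 | 6,7-epoxy diol | CC(C)[C@]1(O)CC[C@]2(C)C[C@@H]3O[C@]3(C)C[C@H](O)[C@H]21 | intermediate
14 | 4-acetoxybenzoyl chloride | CC(=O)Oc1ccc(cc1)C(Cl)=O | starting material
15 | 9-(4-acetoxybenzoate) of 13 | CC(C)[C@]1(O)CC[C@]2(C)C[C@@H]3O[C@]3(C)C[C@H](OC(=O)c3ccc(OC(C)=O)cc3)[C@H]21 | intermediate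
16 | target | CC(C)[C@]1(O)CC[C@]2(C)C[C@@H]3O[C@]3(C)C[C@H](OC(=O)c3ccc(O)cc3)[C@H]21 | target

**Total steps:** 14. **Longest linear sequence:** 14, from citral; 4-acetoxybenzoyl chloride is purchased.

**Three steps most likely to fail**
1. **Step 7, the [5+2] cycloaddition.** A quaternary cyclopropane carbon, an α-methylvinyl group and a free OH may slow it or erode chirality transfer.
   - Fallback: build the same β-hydroxy ketone 11 by Cu-catalysed enantioselective conjugate allylation of 3-methylcyclopent-2-enone, trapping the enolate in an aldol with 3-methylbut-3-enal, and closing the ring by RCM to form C6=C7.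
2. **Step 9 (with step 10), facial selectivity at C9/C10.** Epoxidation may not be selective, or SmI2 protonation may give the cis ring fusion.
   - Fallback: add PhMe2Si-cuprate 1,4 to enone 9, then Fleming–Tamao oxidation to give the 9-OH with retention, with the silyl group delivered anti to the methyl. Epimerise C10 with DBU if needed.
3. **Step 11, isopropyl addition to the hindered C1 ketone.** Enolisation, hydride reduction or retro-aldol of the β-alkoxide may compete.
   - Fallback: add isopropenylcerium (non-basic), then hydrogenate the isopropenyl group with OH-directed Crabtree catalyst. This exploits the free tertiary OH and the more hindered trisubstituted ring alkene.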